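3 questions stand over delta and gamma, two flasks that differ in protic impurity: how large each excess of left-handed product is at the end, and which is higher.

| setting | spring | dawn | delta | gamma |
|---|---|---|---|---|
| left-handed substrate | 1.5 M | 1.5 M | 1.5 M | 1.5 M |
| right-handed substrate | 1.5 M | 1.5 M | 1.5 M | 1.5 M |
| partner | 1.8 M | 1.8 M | 1.80 M | 1.80 M |
| protic impurity | 0.027 M | 0.062 M | 0.0750 M | 0.0400 M |
| free catalyst | 38 mM | 38 mM | 38 mM | 38 mM |
| remark | run made earlier | run made earlier |  |  |
| time |  |  | 30 min | 30 min |

| run | time / min | left-handed product / % | right-handed product / % |
|---|---|---|---|
| spring | 1.33 | 15.0 | 6.1 |
| spring | 4.00 | 26.2 | 13.5 |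
| spring | 8.00 | 32.3 | 16.9 |
| spring | 10.0 | 33.2 | 17.1 |
| spring | 15.0 | 34.7 | 19.4 |
| dawn | 3.00 | 23.2 | 11.8 |
| dawn | 6.00 | 28.5 | 16.7 |
| dawn | 10.0 | 32.3 | 17.7 |
| dawn | 12.0 | 34.3 | 18.5 |
| dawn | 15.0 | 34.0 | 19.1 |

(standard deviation of a reading: 0.5 percentage points)

* the winner by excess of left-handed product over right-handed product in the product; "neither" if no more than 2 percentage points parts them (delta / gamma / neither)
* excess of left-handed product over right-handed product in the product at the end, delta
* excess of left-handed product over right-handed product in the product at the end, gamma

- free catalyst is single-handed; left-handed substrate and right-handed substrate are mirror images of each other, charged as a racemate, each of them at the stated concentration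
- the numbers in the tables scatter with a standard deviation of 0.5 percentage points
- an excess is the difference of the two amounts in percent of their sum
- an excess is below zero if the other one leads

The runs read as a ladder. On the first rung, spring holds 39.7% of both substrates as product after 4.00 min. On the second it holds 54.1% after 15.0 min, below the 60.0% that charged partner allows at one partner per product. The third rung is the asked 30 min, twice that last reading. Dawn carries more impurity, yet after 10.0 min it reads 50.0% against spring's 50.3%, which is within the scatter.

So we drop the clock. Suppose each substrate reacts in proportion to its own amount, with the same partner and catalyst. Dividing one rate by the other then cancels time, and the logarithm of the fraction of left-handed substrate remaining, over that of right-handed substrate remaining, stays fixed. This ratio is the selectivity factor. Spring's last reading gives 2.41, and dawn's gives 2.37.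

With that factor fixed, excess follows product, not time. In the spring readings it falls from 32.0% to 28.3% between those two rungs while product rises by 14 percentage points, so the fall in excess is a fraction 0.258 of the rise in product. If delta's extra impurity takes one partner each, delta makes 1.2 points less product than gamma, and its excess stands higher by 0.3 points, less than the margin. We commit to about 28.3% for both, delta barely ahead.

The forecast says 27% for delta, 27.5% for gamma and neither: “The two runs differ by under 1 point, so neither wins”. It sets gamma slightly ahead, where we set delta.

Delta ends at 27.6%, gamma at 27.3%, so the winner is neither.

    partner + free catalyst + left-handed substrate → free catalyst + left-handed product (k = 5.00 L² mol⁻² min⁻¹)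
    partner + free catalyst + right-handed substrate → free catalyst + right-handed product (k = 2.10 L² mol⁻² min⁻¹)
    partner → decomposed reagent (k = 0.0130 min⁻¹)
    partner + protic impurity → quenched reagent (k = 0.350 L mol⁻¹ min⁻¹)
    partner + free catalyst → spent catalyst (k = 0.00280 L mol⁻¹ min⁻¹)

At 30.0 min in delta, partner's half-life is 8.2 min by the left-handed step against 4.1 h by quenching. Partner stands at 0.24% of its charge, with 60% of right-handed substrate left. From that remainder, the selectivity factor gives delta an excess of 27.8%. The neighbour of delta charged with 0.72 M of partner keeps 86% of right-handed substrate, so the same factor gives 37.0%, and the excess of that flask ends at 36.6%.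

(Readings and results were computed on assumed constants.)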